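## Retrosynthetic overview

1. Target ⇒ an ω-aldehyde whose C11–C13 allyl bromide is held in a six-membered lactone on O9. Allylchromium addition forms C6–C7 (the farnesyl C1–C10 bond of germacrene biosynthesis); O6 then takes the C12 acyl group from O9 (6,12-lactonisation) and frees 9-OH.
2. Tether lactone ⇒ ring-closing metathesis of a 9-O-[2-(bromomethyl)acrylate] onto a C7 vinyl group.
3. C8–C9 bond and both carbinol centres ⇒ catalytic asymmetric γ-angeloyloxyallylation of an (E)-2-formyl enoate; the angelate arrives with C7–C8.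
4. Formyl enoate ⇒ (S)-citronellal (C1–C6 and the C4 methyl centre) plus methyl acrylate (C9, C10, C14) by Morita–Baylis–Hillman reaction, SN2' bromination and Kornblum oxidation.
5. Ring order: temporary six-membered lactone → ten-membered carbocycle → five-membered lactone, the last two in one flask.

Assumption: atoms carry germacranolide numbers (C12 lactone carbonyl, C13 exocyclic methylene, C14 ester carbon, C15 methyl), and the (R,R)-salen ligand of step 8 is taken to give the (8S,9S) adduct; if the sense is opposite, its enantiomer is used.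

## Route

Step 1
Reactants: 1 (S)-citronellal
Product: 2 (6S)-8,8-dimethoxy-2,6-dimethyloct-2-ene
Conditions: HC(OMe)3, PPTS (cat.), MeOH, 0 °C → rt
Reagents that add atoms: trimethyl orthoformate, COC(OC)OC
Why: Acid-catalysed acetalisation with the orthoformate as water scavenger masks the C6 aldehyde, the mild acid avoiding the carbonyl-ene cyclisation of citronellal; the C4 centre is untouched.

Step 2
Reactants: 2 (6S)-8,8-dimethoxy-2,6-dimethyloct-2-ene
Product: 4 (4S)-6,6-dimethoxy-4-methylhexanal, via ozonide 3 (not isolated)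
Conditions: O3, CH2Cl2, −78 °C; then Me2S, −78 °C → rt
Reagents that add atoms: ozone, [O-][O+]=O
Why: Ozonolysis of the electron-rich trisubstituted alkene with reductive work-up gives the C1 aldehyde while the acetal is inert.

Step 3
Reactants: 4 (4S)-6,6-dimethoxy-4-methylhexanal; 5 methyl acrylate
Product: 6 methyl (6S)-3-hydroxy-8,8-dimethoxy-6-methyl-2-methylideneoctanoate
Conditions: DABCO (1 equiv), 5 (3 equiv), 1,4-dioxane/H2O 1:1, rt, 48 h
Reagents that add atoms: none
Why: The Morita–Baylis–Hillman reaction adds C10, C14 and C9 in one step; the new carbinol centre is formed as both epimers and is destroyed in step 4.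

Step 4
Reactants: 6 methyl (6S)-3-hydroxy-8,8-dimethoxy-6-methyl-2-methylideneoctanoate
Product: 7 methyl (2Z,6S)-2-(bromomethyl)-8,8-dimethoxy-6-methyloct-2-enoate
Conditions: NBS, Me2S, CH2Cl2, 0 °C → rt
Reagents that add atoms: N-bromosuccinimide, O=C1CCC(=O)N1Br
Why: Corey–Kim-type activation of the Baylis–Hillman alcohol followed by SN2' bromide delivery gives the (Z)-2-(bromomethyl)enoate, which fixes the C1=C10 geometry with the chain trans to CO2Me.

Step 5
Reactants: 7 methyl (2Z,6S)-2-(bromomethyl)-8,8-dimethoxy-6-methyloct-2-enoate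
Product: 8 methyl (2E,6S)-2-formyl-8,8-dimethoxy-6-methyloct-2-enoate
Conditions: NMO (3 equiv), 4 Å MS, MeCN, 0 °C → rt; used at once
Reagents that add atoms: N-methylmorpholine N-oxide, C[N+]1([O-])CCOCC1
Why: Kornblum–Ganem oxidation (N-oxide displacement of the primary allylic bromide, then elimination) gives the C9 aldehyde without touching the alkene geometry; immediate use limits E/Z drift of this doubly activated alkene.

Step 6
Reactants: 9 angelic acid
Product: 10 angeloyl chloride
Conditions: 1-chloro-N,N,2-trimethylprop-1-en-1-amine, CH2Cl2, 0 °C → rt; distil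
Reagents that add atoms: 1-chloro-N,N,2-trimethylprop-1-en-1-amine, CC(C)=C(Cl)N(C)C
Why: The chloroenamine forms the acid chloride under neutral conditions, so the (Z)-angeloyl geometry does not isomerise to tigloyl.

Step 7
Reactants: 10 angeloyl chloride; 11 acrolein
Product: 12 3-chloroprop-1-en-1-yl (2Z)-2-methylbut-2-enoate
Conditions: ZnCl2 (2 mol%), CH2Cl2, −20 °C → rt
Reagents that add atoms: none
Why: Lewis-acid-catalysed 1,4-addition of an acyl chloride to acrolein gives the γ-acyloxyallyl chloride; both enol ester isomers converge in step 8.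

Step 8
Reactants: 8 methyl (2E,6S)-2-formyl-8,8-dimethoxy-6-methyloct-2-enoate; 12 3-chloroprop-1-en-1-yl (2Z)-2-methylbut-2-enoate
Product: 14 methyl (2E,6S)-2-[(1S,2S)-1-hydroxy-2-{[(2Z)-2-methylbut-2-enoyl]oxy}but-3-en-1-yl]-8,8-dimethoxy-6-methyloct-2-enoate, via silyl ether 13 (not isolated)
Conditions: CrCl3 (10 mol%), (R,R)-N,N'-bis(3,5-di-tert-butylsalicylidene)-1,2-cyclohexanediamine (10 mol%), Et3N (20 mol%), Mn powder, Me3SiCl, MeCN, rt; then citric acid, MeOH, 0 °C
Reagents that add atoms: none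
Why: Catalytic asymmetric Nozaki–Hiyama–Kishi-type γ-acyloxyallylation, in which the salen-bound allylchromium adds through C8 to the aldehyde to give the syn 8-acyloxy-9-ol with the ligand setting C8 and C9, and immediate O-silylation blocks O8→O9 angeloyl migration.

Step 9
Reactants: 14 the syn hydroxy angelate from step 8; 15 2-(bromomethyl)prop-2-enoic acid
Product: 17 methyl (2E,6S)-2-[(1S,2S)-1-{[2-(bromomethyl)prop-2-enoyl]oxy}-2-{[(2Z)-2-methylbut-2-enoyl]oxy}but-3-en-1-yl]-8,8-dimethoxy-6-methyloct-2-enoate, via acid chloride 16 (not isolated)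
Conditions: 15 (1.5 equiv), 1-chloro-N,N,2-trimethylprop-1-en-1-amine (1.4 equiv), CH2Cl2, 0 °C; then 14, 2,6-lutidine, −20 → 0 °C
Reagents that add atoms: none
Why: Acylation of the only free hydroxyl by an acid chloride made under neutral conditions, the hindered weakly nucleophilic base avoiding SN2' attack on the bromomethyl acrylate and angeloyl migration; no stereocentre is touched.

Step 10
Reactants: 17 the bis-ester triene from step 9
Product: 18 methyl (2E,6S)-2-[(2S,3S)-5-(bromomethyl)-3-{[(2Z)-2-methylbut-2-enoyl]oxy}-6-oxo-3,6-dihydro-2H-pyran-2-yl]-8,8-dimethoxy-6-methyloct-2-enoate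
Conditions: second-generation Hoveyda–Grubbs catalyst RuCl2(H2IMes)(=CH-C6H4-2-O-i-Pr) (5 mol%), toluene, 60 °C, 5 mM
Reagents that add atoms: none
Why: Ring-closing metathesis joins the terminal vinyl group and the 1,1-disubstituted acrylate into the six-membered unsaturated lactone (the trisubstituted, electron-poor angelate and C1=C10 alkenes stay out), which locks C8 cis to the C12 carbonyl across C7=C11.

Step 11
Reactants: 18 the bromomethyl dihydropyranone acetal
Product: 19 methyl (2E,6S)-2-[(2S,3S)-5-(bromomethyl)-3-{[(2Z)-2-methylbut-2-enoyl]oxy}-6-oxo-3,6-dihydro-2H-pyran-2-yl]-6-methyl-8-oxooct-2-enoate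
Conditions: p-TsOH·H2O (10 mol%), acetone/H2O 20:1, rt
Reagents that add atoms: water, O
Why: Acid-catalysed hydrolysis of the dimethyl acetal frees the C6 aldehyde; the allylic bromide, the lactone and the esters are stable to dilute acid.

Step 12
Reactants: 19 the bromomethyl dihydropyranone aldehyde
Product: 23 the target, methyl (3aS,4S,5S,6E,10S,11aR)-5-hydroxy-10-methyl-3-methylidene-4-{[(2Z)-2-methylbut-2-enoyl]oxy}-2-oxo-2,3,3a,4,5,8,9,10,11,11a-decahydrocyclodeca[b]furan-6-carboxylate, via allylchromium dichloride 20 (not isolated), via bridged lactone alkoxide 21 (not isolated), via target chromium alkoxide 22 (not isolated)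
Conditions: CrCl2 (6 equiv), THF/DMF 4:1, rt, syringe-pump addition of 19 to 1 mM; then 1 M HCl, 0 °C
Reagents that add atoms: none
Why: Proposed new method: divalent chromium turns the allylic bromide into an allylchromium whose γ-carbon C7 adds to the tethered aldehyde (closest known type: intramolecular Nozaki–Hiyama–Kishi allylation with 2-(bromomethyl)acrylate and 3-(bromomethyl)butenolide donors) through a Zimmerman–Traxler chair in which the lactone ring fixes C8 trans to CH2Cr, so C5 and C8 are both equatorial and the anti adduct (H6/H7 trans) forms, while attack on the face of C7 opposite the pseudoaxial 8-angeloyloxy group sets 7S and 6R; the O6 chromium alkoxide then takes the C12 acyl group from O9 (strained bridged six-membered lactone → trans-fused five-membered lactone), freeing 9-OH on acidic work-up.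

## Compound list

1 | (S)-citronellal, (3S)-3,7-dimethyloct-6-enal | O=CC[C@@H](C)CCC=C(C)C | starting material
2 | (6S)-8,8-dimethoxy-2,6-dimethyloct-2-ene | COC(OC)C[C@@H](C)CCC=C(C)C | intermediate
3 | 3-[(3S)-5,5-dimethoxy-3-methylpentyl]-5,5-dimethyl-1,2,4-trioxolane (ozonide, ring CH centre unassigned) | COC(OC)C[C@@H](C)CCC1OOC(C)(C)O1 | intermediate (not isolated)
4 | (4S)-6,6-dimethoxy-4-methylhexanal | COC(OC)C[C@@H](C)CCC=O | intermediate
5 | methyl acrylate | C=CC(=O)OC | starting material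
6 | methyl (6S)-3-hydroxy-8,8-dimethoxy-6-methyl-2-methylideneoctanoate (both C3 epimers) | COC(OC)C[C@@H](C)CCC(O)C(=C)C(=O)OC | intermediate
7 | methyl (2Z,6S)-2-(bromomethyl)-8,8-dimethoxy-6-methyloct-2-enoate | COC(OC)C[C@@H](C)CC/C=C(\CBr)C(=O)OC | intermediate
8 | methyl (2E,6S)-2-formyl-8,8-dimethoxy-6-methyloct-2-enoate | COC(OC)C[C@@H](C)CC/C=C(\C=O)C(=O)OC | intermediate
9 | angelic acid, (2Z)-2-methylbut-2-enoic acid | OC(=O)/C(C)=C\C | starting material
10 | angeloyl chloride, (2Z)-2-methylbut-2-enoyl chloride | ClC(=O)/C(C)=C\C | intermediate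
11 | acrolein | C=CC=O | starting material
12 | 3-chloroprop-1-en-1-yl (2Z)-2-methylbut-2-enoate (E/Z mixture at the enol ester) | ClCC=COC(=O)/C(C)=C\C | intermediate
13 | methyl (2E,6S)-8,8-dimethoxy-6-methyl-2-[(1S,2S)-2-{[(2Z)-2-methylbut-2-enoyl]oxy}-1-[(trimethylsilyl)oxy]but-3-en-1-yl]oct-2-enoate | COC(OC)C[C@@H](C)CC/C=C(/C(=O)OC)[C@H](O[Si](C)(C)C)[C@@H](OC(=O)/C(C)=C\C)C=C | intermediate (not isolated)
14 | methyl (2E,6S)-2-[(1S,2S)-1-hydroxy-2-{[(2Z)-2-methylbut-2-enoyl]oxy}but-3-en-1-yl]-8,8-dimethoxy-6-methyloct-2-enoate | COC(OC)C[C@@H](C)CC/C=C(/C(=O)OC)[C@H](O)[C@@H](OC(=O)/C(C)=C\C)C=C | intermediate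
15 | 2-(bromomethyl)prop-2-enoic acid | OC(=O)C(=C)CBr | starting material
16 | 2-(bromomethyl)prop-2-enoyl chloride | ClC(=O)C(=C)CBr | intermediate (not isolated)
17 | methyl (2E,6S)-2-[(1S,2S)-1-{[2-(bromomethyl)prop-2-enoyl]oxy}-2-{[(2Z)-2-methylbut-2-enoyl]oxy}but-3-en-1-yl]-8,8-dimethoxy-6-methyloct-2-enoate | COC(OC)C[C@@H](C)CC/C=C(/C(=O)OC)[C@H](OC(=O)C(=C)CBr)[C@@H](OC(=O)/C(C)=C\C)C=C | intermediate
18 | methyl (2E,6S)-2-[(2S,3S)-5-(bromomethyl)-3-{[(2Z)-2-methylbut-2-enoyl]oxy}-6-oxo-3,6-dihydro-2H-pyran-2-yl]-8,8-dimethoxy-6-methyloct-2-enoate | COC(OC)C[C@@H](C)CC/C=C(/C(=O)OC)[C@@H]1OC(=O)C(CBr)=C[C@@H]1OC(=O)/C(C)=C\C | intermediate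
19 | methyl (2E,6S)-2-[(2S,3S)-5-(bromomethyl)-3-{[(2Z)-2-methylbut-2-enoyl]oxy}-6-oxo-3,6-dihydro-2H-pyran-2-yl]-6-methyl-8-oxooct-2-enoate | O=CC[C@@H](C)CC/C=C(/C(=O)OC)[C@@H]1OC(=O)C(CBr)=C[C@@H]1OC(=O)/C(C)=C\C | intermediate
20 | allylchromium dichloride of 19 (trivalent chromium on C13) | O=CC[C@@H](C)CC/C=C(/C(=O)OC)[C@@H]1OC(=O)C(C[Cr](Cl)Cl)=C[C@@H]1OC(=O)/C(C)=C\C | intermediate (not isolated)
21 | O6 dichlorochromium alkoxide of the (4S,6R,7S,8S,9S) ten-membered carbocycle still carrying the 9,12 six-membered lactone bridge (8-angelate, 14-methyl ester, 11(13)-methylene) | C=C1C(=O)O[C@@H]2[C@@H](OC(=O)/C(C)=C\C)[C@@H]1[C@H](O[Cr](Cl)Cl)C[C@@H](C)CC/C=C2/C(=O)OC | intermediate (not isolated)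
22 | O9 dichlorochromium alkoxide of the target | C=C1C(=O)O[C@@H]2C[C@@H](C)CC/C=C(/C(=O)OC)[C@H](O[Cr](Cl)Cl)[C@@H](OC(=O)/C(C)=C\C)[C@@H]12 | intermediate (not isolated)
23 | CNP0552150.1, methyl (3aS,4S,5S,6E,10S,11aR)-5-hydroxy-10-methyl-3-methylidene-4-{[(2Z)-2-methylbut-2-enoyl]oxy}-2-oxo-2,3,3a,4,5,8,9,10,11,11a-decahydrocyclodeca[b]furan-6-carboxylate; germacranolide numbering (4S,6R,7S,8S,9S) | C=C1C(=O)O[C@@H]2C[C@@H](C)CC/C=C(/C(=O)OC)[C@H](O)[C@@H](OC(=O)/C(C)=C\C)[C@@H]12 | target

## Step count and risks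

Total step count: 12. Longest linear sequence: 10 (steps 1–5 and 8–12); steps 6 and 7 are a two-step side branch.

Most likely to fail, 1: step 12. The allylchromium 20 could expel the 8-angelate by vinylogous β-elimination before it closes, the ten-membered closure could be slow, or the aldehyde could add to the wrong face of C7. The fallback replaces the organochromium by an isolable, non-basic allylboronate. It sets out from 14, which is esterified with 2-[(4,4,5,5-tetramethyl-1,3,2-dioxaborolan-2-yl)methyl]prop-2-enoic acid (DCC, cat. DMAP) to give the boronate bis-ester F1. Ring-closing metathesis as in step 10 gives the cyclic allylboronate acetal F2, and acetal hydrolysis as in step 11 gives the cyclic allylboronate aldehyde F3. Under Sc(OTf)3 catalysis at high dilution F3 closes by intramolecular allylboration through the same chair; the same acyl transfer and aqueous work-up bring the route back at 23.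

Most likely to fail, 2: step 8. The catalytic acyloxyallylation may give insufficient syn selectivity or enantioselectivity with an angelate donor, the angelate may migrate, or aldehyde 8 may lose its alkene geometry. The fallback uses a stoichiometric chiral reagent and brings the angelate in later. It sets out from 8, which is treated with [(Z)-γ-(methoxymethoxy)allyl]diisopinocampheylborane (from allyl methoxymethyl ether, s-BuLi, (Ipc)2BOMe and BF3·OEt2; −78 °C, ethanolamine work-up) to give the syn 8-methoxymethoxy-9-ol F4. Acylation as in step 9 gives the 9-O-[2-(bromomethyl)acrylate] F5. Aqueous HCl in THF removes the methoxymethyl group and the acetal to give the 8-hydroxy aldehyde F6. Angeloyl chloride 10 with 2,6-lutidine gives the angelate aldehyde F7, and ring-closing metathesis as in step 10 brings the route back at 19.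

Most likely to fail, 3: step 10. The bromomethyl acrylate may be too labile to install cleanly in step 9, or its allylic bromide may intercept the ruthenium carbene. The fallback introduces the bromide only after the ring is closed. It sets out from 14, which is esterified with 2-{[(tert-butyldimethylsilyl)oxy]methyl}prop-2-enoic acid (DCC, cat. DMAP) to give the silyloxymethyl acrylate F8. Ring-closing metathesis gives the silyloxymethyl dihydropyranone F9, HF·pyridine gives the hydroxymethyl dihydropyranone F10, and CBr4/PPh3 brings the route back at 18.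

## Further compounds

F1 | step 12 | methyl (2E,6S)-8,8-dimethoxy-6-methyl-2-[(1S,2S)-2-{[(2Z)-2-methylbut-2-enoyl]oxy}-1-({2-[(4,4,5,5-tetramethyl-1,3,2-dioxaborolan-2-yl)methyl]prop-2-enoyl}oxy)but-3-en-1-yl]oct-2-enoate | COC(OC)C[C@@H](C)CC/C=C(/C(=O)OC)[C@H](OC(=O)C(=C)CB1OC(C)(C)C(C)(C)O1)[C@@H](OC(=O)/C(C)=C\C)C=C
F2 | step 12 | analogue of 18 with CH2B(pin) in place of CH2Br | COC(OC)C[C@@H](C)CC/C=C(/C(=O)OC)[C@@H]1OC(=O)C(CB2OC(C)(C)C(C)(C)O2)=C[C@@H]1OC(=O)/C(C)=C\C
F3 | step 12 | analogue of 19 with CH2B(pin) in place of CH2Br | O=CC[C@@H](C)CC/C=C(/C(=O)OC)[C@@H]1OC(=O)C(CB2OC(C)(C)C(C)(C)O2)=C[C@@H]1OC(=O)/C(C)=C\C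
F4 | step 8 | methyl (2E,6S)-2-[(1S,2S)-1-hydroxy-2-(methoxymethoxy)but-3-en-1-yl]-8,8-dimethoxy-6-methyloct-2-enoate | COC(OC)C[C@@H](C)CC/C=C(/C(=O)OC)[C@H](O)[C@@H](OCOC)C=C
F5 | step 8 | methyl (2E,6S)-2-[(1S,2S)-1-{[2-(bromomethyl)prop-2-enoyl]oxy}-2-(methoxymethoxy)but-3-en-1-yl]-8,8-dimethoxy-6-methyloct-2-enoate | COC(OC)C[C@@H](C)CC/C=C(/C(=O)OC)[C@H](OC(=O)C(=C)CBr)[C@@H](OCOC)C=C
F6 | step 8 | methyl (2E,6S)-2-[(1S,2S)-1-{[2-(bromomethyl)prop-2-enoyl]oxy}-2-hydroxybut-3-en-1-yl]-6-methyl-8-oxooct-2-enoate | O=CC[C@@H](C)CC/C=C(/C(=O)OC)[C@H](OC(=O)C(=C)CBr)[C@@H](O)C=C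
F7 | step 8 | methyl (2E,6S)-2-[(1S,2S)-1-{[2-(bromomethyl)prop-2-enoyl]oxy}-2-{[(2Z)-2-methylbut-2-enoyl]oxy}but-3-en-1-yl]-6-methyl-8-oxooct-2-enoate | O=CC[C@@H](C)CC/C=C(/C(=O)OC)[C@H](OC(=O)C(=C)CBr)[C@@H](OC(=O)/C(C)=C\C)C=C
F8 | step 10 | analogue of 17 with CH2OSi(t-Bu)Me2 in place of CH2Br | COC(OC)C[C@@H](C)CC/C=C(/C(=O)OC)[C@H](OC(=O)C(=C)CO[Si](C)(C)C(C)(C)C)[C@@H](OC(=O)/C(C)=C\C)C=C
F9 | step 10 | analogue of 18 with CH2OSi(t-Bu)Me2 in place of CH2Br | COC(OC)C[C@@H](C)CC/C=C(/C(=O)OC)[C@@H]1OC(=O)C(CO[Si](C)(C)C(C)(C)C)=C[C@@H]1OC(=O)/C(C)=C\C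
F10 | step 10 | analogue of 18 with CH2OH in place of CH2Br | COC(OC)C[C@@H](C)CC/C=C(/C(=O)OC)[C@@H]1OC(=O)C(CO)=C[C@@H]1OC(=O)/C(C)=C\C
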